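**Retrosynthetic overview**
1. Target 27 ← ring C quinone unveiled last (Teuber oxidation, desilylation) from phenol 25; ring C ← Danheiser benzannulation of diazo ketone 19 (C8=C9 as the vinyl unit) with siloxyalkyne 22.
2. 19 ← tricyclic enoate 11: the C6=C7 alkene becomes the C7 ketone, which pulls C9=C20 into the C8=C9 position and is then turned into the 7α-acetate.
3. 11 ← cycloheptadiene 8: lactone by acyl transfer to the C10 oxygen, then ring A by C3–C4 enolate alkylation (the bridge sets C4).
4. 8 ← vinyldiazoacetate 6 + diene 2 by a rhodium-catalysed (4+3) union that forms C8–C9 and C5–C10 and closes ring B. The enabling feature is that ring B is a seven-membered carbocycle in which a three-carbon unit C9–C20–C10 (oxygen on C10, a carboxyl carbon on C9) faces a four-carbon unit C5–C6–C7–C8, the retron of a vinylcarbene/diene cycloaddition.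
5. Ring order: B (step 4), lactone (step 5), A (step 6), C (step 14).

Key step: step 4

Remark: locants are those of the icetexane skeleton of the target; 2 is racemic, so 7 to 10 are carried as C4 epimers (that centre is left open in their SMILES) until step 6 erases and resets it, and the enantiomer of Rh2(DOSP)4 is chosen so that 7 is formed as drawn.

**Route**

Step 1
Reactants: 1 ethyl sorbate
Product: 2 ethyl (E)-2-methylhexa-3,5-dienoate (racemic)
Conditions: LiN(iPr)2, HMPA, THF, −78 °C; MeI
Reagents that add atoms: iodomethane, CI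
Why: Deprotonation at the terminal methyl gives the extended trienolate, which is alkylated at the α-carbon (deconjugative α-alkylation) and leaves the (E)-3,5-diene; the new α-centre is uncontrolled and is erased in step 6.

Step 2
Reactants: 3 5-chloropent-1-yne
Product: 4 (E)-5-chloro-1-iodopent-1-en-2-yl acetate (iodine trans to acetoxy)
Conditions: IPy2BF4, HBF4·OEt2, AcOH, CH2Cl2, −60 °C→rt
Reagents that add atoms: bis(pyridine)iodonium tetrafluoroborate, c1cc[n+](cc1)[I-][n+]1ccccc1.F[B-](F)(F)F; acetic acid, CC(=O)O
Why: Iodonium activation of the terminal alkyne and Markovnikov anti attack of acetic acid (iodo-acetoxylation) should place iodine and acetoxy trans, which fixes the enol-ester geometry the key step needs.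

Step 3
Reactants: 4 (E)-5-chloro-1-iodopent-1-en-2-yl acetate; 5 tert-butyl diazoacetate
Product: 6 tert-butyl (E)-4-acetoxy-7-chloro-2-diazohept-3-enoate (diazo carbon trans to acetoxy)
Conditions: Pd(PPh3)4 (5 mol%), Et3N, n-Bu4NBr, MeCN, rt
Reagents that add atoms: none
Why: Palladium-catalysed cross-coupling of a vinyl iodide with a diazoacetate keeps the diazo group and retains the alkene geometry, so the future C9 ends up trans to the acetoxy group and cis to the chloropropyl chain.

Step 4
Reactants: 6 tert-butyl (E)-4-acetoxy-7-chloro-2-diazohept-3-enoate; 2 ethyl (E)-2-methylhexa-3,5-dienoate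
Product: 8 tert-butyl 3-acetoxy-3-(3-chloropropyl)-4-(1-ethoxy-1-oxopropan-2-yl)cyclohepta-1,5-diene-1-carboxylate (acetoxy on C10 and propionate arm on C5 cis), via cis-divinylcyclopropane 7 (not isolated)
Conditions: Rh2(DOSP)4 (1 mol%, its enantiomer chosen for 7), 2 (3 equiv), hexanes, −40 °C→rt; then PhMe, 100 °C
Reagents that add atoms: none
Why: Rh2(DOSP)4 turns 6 into a donor/acceptor rhodium vinylcarbenoid that cyclopropanates the terminal alkene of 2 (carbenoid carbon C9 to C8 and C7) to give 7, which on heating undergoes a boat-like Cope rearrangement that forms C5–C10 and breaks C7–C9, so that C8–C9 and C5–C10 are the two new bonds that remain; the closest known reaction type is the rhodium-catalysed tandem cyclopropanation/Cope rearrangement (formal (4+3) cycloaddition) of vinyldiazoacetates with 1,3-dienes. The transient three-membered ring closes by carbene (2+1) addition and ring B, the only ring kept, closes in the [3,3] shift as a 1,4-cycloheptadiene (C9=C20, C6=C7). Absolute configuration should come from the chiral prolinate catalyst at the cyclopropanation and is relayed stereospecifically through the boat transition state: the outward (E) acetoxy group on C10 and the outward (E) propionate carbon C4 on C5 end up cis, while the inward chloropropyl chain and H5 take the other face, which sets the oxygenated quaternary C10 and C5 together. The step needs regioselectivity for the unsubstituted vinyl end of 2 (trans-1,2-disubstituted alkenes are poor partners for donor/acceptor carbenoids), cis-divinyl diastereoselectivity (the alkene substituent prefers the side of the donor vinyl group) and a Cope rearrangement despite the inward alkyl chain (secured by heating).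

Step 5
Reactants: 8 cycloheptadiene diester
Product: 10 cis-fused γ-lactone (C19–O–C10) bearing the 3-chloropropyl chain on C10 and the tert-butyl ester on C9, via hydroxy diester 9 (not isolated)
Conditions: NaOEt (0.2 equiv), EtOH, 0 °C→rt
Reagents that add atoms: none
Why: Ethoxide transesterifies the tertiary acetate and the freed C10 alkoxide, cis to the propionate arm, closes the five-membered lactone on the ethyl ester with retention at C10; the tert-butyl ester is too hindered and geometrically out of reach.

Step 6
Reactants: 10 cis-fused γ-lactone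
Product: 11 tricyclic 19,10-lactone with ring A closed (C6=C7 and C9=C20 double bonds, tert-butyl ester on C9, 5α-H, C18 methyl exo)
Conditions: KN(SiMe3)2 (1.2 equiv), n-Bu4NI (cat.), THF, −78 °C→rt
Reagents that add atoms: none
Why: Intramolecular alkylation of the lactone enolate by the primary chloride (6-exo-tet) closes ring A as a bicyclo[3.2.1] lactone; the tether on C10 can reach C4 only from the face of H5, so C4 is set by the bridge and the trans A/B relationship follows.

Step 7
Reactants: 11 tricyclic lactone diene
Product: 12 7α-alcohol (C7–OH, C6H2; C9=C20 enoate intact)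
Conditions: 9-BBN, THF, 0 °C→rt; then NaBO3·4H2O, H2O
Reagents that add atoms: sodium perborate, [Na+].[Na+].O[B-]1(O)OO[B-](O)(O)OO1
Why: Hydroboration–oxidation with bulky 9-BBN should place boron on C7, the alkene carbon remote from the congested C5 methine, on the face anti to the lactone bridge; the electron-poor enoate is left alone and the new centre is removed in step 8.

Step 8
Reactants: 12 7α-alcohol
Product: 14 7-oxo-8-ene ester (C7 ketone conjugated with C8=C9, C20 now CH2), via β,γ-unsaturated ketone 13 (not isolated)
Conditions: Dess–Martin periodinane, CH2Cl2, rt; then SiO2, CH2Cl2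
Reagents that add atoms: none
Why: Dess–Martin oxidation gives the C7 ketone, whose doubly activated C8 methylene lets the C9=C20 bond move into conjugation through the enol, which fixes the C8=C9 unsaturation needed for ring C without any base that could expel the C10 carboxylate.

Step 9
Reactants: 14 7-oxo-8-ene ester
Product: 15 7β-allylic alcohol
Conditions: NaBH4, CeCl3·7H2O, MeOH, −78 °C
Reagents that add atoms: none
Why: Luche 1,2-reduction of the enone, in which hydride should attack C7 from the α-face, away from C4 and the lactone bridge, to give the 7β-alcohol without touching the esters.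

Step 10
Reactants: 15 7β-allylic alcohol
Product: 16 7α-acetate (tert-butyl ester)
Conditions: PPh3, DIAD, AcOH, PhMe, 0 °C→rt
Reagents that add atoms: acetic acid, CC(=O)O
Why: Mitsunobu esterification inverts C7 by SN2 displacement of the oxyphosphonium and installs the 7α-acetate of the target; SN2' attack is blocked because the far alkene carbon C9 is fully substituted.

Step 11
Reactants: 16 7α-acetate tert-butyl ester
Product: 17 carboxylic acid
Conditions: CF3CO2H, CH2Cl2, 0 °C→rt
Reagents that add atoms: none
Why: Acidolysis of the tert-butyl ester (loss of isobutene) frees the acid while the acetate and the hindered lactone survive.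

Step 12
Reactants: 17 carboxylic acid
Product: 19 α-diazo ketone, via acid chloride 18 (not isolated)
Conditions: (COCl)2, DMF (cat.), CH2Cl2, 0 °C; then Me3SiCHN2, MeCN/THF, 0 °C
Reagents that add atoms: (trimethylsilyl)diazomethane, C[Si](C)(C)C=[N+]=[N-]
Why: Arndt–Eistert-type acylation of the silyl diazomethane by the acid chloride gives the diazo ketone; the trisubstituted electron-poor alkene should be too hindered for dipolar cycloaddition at 0 °C.

Step 13
Reactants: 20 ethyl isobutyrate
Product: 22 triisopropyl[(3-methylbut-1-yn-1-yl)oxy]silane, via lithium ynolate 21 (not isolated)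
Conditions: CH2Br2, lithium 2,2,6,6-tetramethylpiperidide, THF, −78 °C; n-BuLi, −78 °C→rt; iPr3SiOTf, −78→0 °C
Reagents that add atoms: dibromomethane, BrCBr; triisopropylsilyl trifluoromethanesulfonate, CC(C)[Si](OS(=O)(=O)C(F)(F)F)(C(C)C)C(C)C
Why: Kowalski ester homologation converts the ester through the dibromo ketone enolate and carbenoid rearrangement into the ynolate, which the hard silyl triflate traps on oxygen.

Step 14
Reactants: 19 α-diazo ketone; 22 siloxyalkyne
Product: 25 ring C phenol (C14–OH, C13 isopropyl, C12–OSi(iPr)3, C11–H; 7α-OAc), via vinylketene 23 (not isolated), via cyclobutenone 24 (not isolated)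
Conditions: 22 (2 equiv), hν (medium-pressure Hg, Pyrex), ClCH2CH2Cl, rt; then 80 °C
Reagents that add atoms: none
Why: Danheiser benzannulation, in which photochemical Wolff rearrangement gives the vinylketene, the siloxyalkyne adds by (2+2), and the 4-alkenylcyclobutenone opens (4π) and recloses (6π) onto C8 to give ring C with the substituent pattern dictated by the polarity of the ynol ether.

Step 15
Reactants: 25 ring C phenol
Product: 26 12-O-triisopropylsilyl quinone
Conditions: (KSO3)2NO, KH2PO4, acetone/H2O, rt
Reagents that add atoms: potassium nitrosodisulfonate, [K+].[K+].[O]N(S(=O)(=O)[O-])S(=O)(=O)[O-]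
Why: Teuber oxidation, in which the nitroxyl radical removes the phenolic hydrogen and oxygenates the free para position C11 to give the para-quinone under buffered conditions that spare the acetate and lactone.

Step 16
Reactants: 26 silyl quinone
Product: 27 7α-acetoxy-6,7-dihydroicetexone
Conditions: HF·pyridine, THF, 0 °C
Reagents that add atoms: none
Why: Acidic fluoride cleavage of the vinylogous silyl ester frees the C12 hydroxyl without the base that could eliminate the C10 carboxylate through C20 or hydrolyse the acetate.

**Compound list**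
1 | ethyl (2E,4E)-hexa-2,4-dienoate (ethyl sorbate) | C/C=C/C=C/C(=O)OCC | starting material
2 | ethyl (E)-2-methylhexa-3,5-dienoate, racemic | CCOC(=O)C(C)/C=C/C=C | intermediate
3 | 5-chloropent-1-yne | C#CCCCCl | starting material
4 | (E)-5-chloro-1-iodopent-1-en-2-yl acetate | CC(=O)O/C(CCCCl)=C/I | intermediate
5 | tert-butyl diazoacetate | CC(C)(C)OC(=O)C=[N+]=[N-] | starting material
6 | tert-butyl (E)-4-acetoxy-7-chloro-2-diazohept-3-enoate | CC(=O)O/C(CCCCl)=C/C(=[N+]=[N-])C(=O)OC(C)(C)C | intermediate
7 | tert-butyl 1-[(E)-2-acetoxy-5-chloropent-1-enyl]-2-[(E)-4-ethoxy-3-methyl-4-oxobut-1-enyl]cyclopropane-1-carboxylate, alkenyl groups cis | CCOC(=O)C(C)/C=C/[C@H]1C[C@@]1(C(=O)OC(C)(C)C)/C=C(/OC(C)=O)CCCCl | intermediate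
8 | tert-butyl 3-acetoxy-3-(3-chloropropyl)-4-(1-ethoxy-1-oxopropan-2-yl)cyclohepta-1,5-diene-1-carboxylate, acetoxy and propionate arm cis | CCOC(=O)C(C)[C@@H]1C=CCC(C(=O)OC(C)(C)C)=C[C@@]1(OC(C)=O)CCCCl | intermediate
9 | the 3-hydroxy analogue of 8 (tertiary C10 alcohol) | CCOC(=O)C(C)[C@@H]1C=CCC(C(=O)OC(C)(C)C)=C[C@@]1(O)CCCCl | intermediate
10 | cis-fused γ-lactone (C19–O–C10) on the cycloheptadiene, 3-chloropropyl on C10 | CC1C(=O)O[C@@]2(CCCCl)C=C(C(=O)OC(C)(C)C)CC=C[C@@H]12 | intermediate
11 | tricyclic 19,10-lactone, rings A and B closed, C6=C7 and C9=C20, tert-butyl ester on C9 | C1=C[C@@H]2[C@]3(CCC[C@]2(C)C(=O)O3)C=C(C(=O)OC(C)(C)C)C1 | intermediate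
12 | 7α-alcohol of 11 (C6H2, C9=C20) | O[C@@H]1C[C@@H]2[C@]3(CCC[C@]2(C)C(=O)O3)C=C(C(=O)OC(C)(C)C)C1 | intermediate
13 | 7-ketone with C9=C20 (β,γ-unsaturated) | O=C1C[C@@H]2[C@]3(CCC[C@]2(C)C(=O)O3)C=C(C(=O)OC(C)(C)C)C1 | intermediate
14 | 7-ketone with C8=C9 (conjugated), C20 CH2 | O=C1C[C@@H]2[C@]3(CCC[C@]2(C)C(=O)O3)CC(C(=O)OC(C)(C)C)=C1 | intermediate
15 | 7β-allylic alcohol | O[C@H]1C[C@@H]2[C@]3(CCC[C@]2(C)C(=O)O3)CC(C(=O)OC(C)(C)C)=C1 | intermediate
16 | 7α-acetate, tert-butyl ester | CC(=O)O[C@@H]1C[C@@H]2[C@]3(CCC[C@]2(C)C(=O)O3)CC(C(=O)OC(C)(C)C)=C1 | intermediate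
17 | 7α-acetate, carboxylic acid | CC(=O)O[C@@H]1C[C@@H]2[C@]3(CCC[C@]2(C)C(=O)O3)CC(C(=O)O)=C1 | intermediate
18 | 7α-acetate, acid chloride | CC(=O)O[C@@H]1C[C@@H]2[C@]3(CCC[C@]2(C)C(=O)O3)CC(C(=O)Cl)=C1 | intermediate
19 | 7α-acetate, diazomethyl ketone | CC(=O)O[C@@H]1C[C@@H]2[C@]3(CCC[C@]2(C)C(=O)O3)CC(C(=O)C=[N+]=[N-])=C1 | intermediate
20 | ethyl isobutyrate | CCOC(=O)C(C)C | starting material
21 | lithium 3-methylbut-1-yn-1-olate | CC(C)C#C[O-].[Li+] | intermediate
22 | triisopropyl[(3-methylbut-1-yn-1-yl)oxy]silane | CC(C)C#CO[Si](C(C)C)(C(C)C)C(C)C | intermediate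
23 | vinylketene from 19 | CC(=O)O[C@@H]1C[C@@H]2[C@]3(CCC[C@]2(C)C(=O)O3)CC(C=C=O)=C1 | intermediate
24 | 4-alkenyl-2-isopropyl-3-siloxycyclobutenone | CC(=O)O[C@@H]1C[C@@H]2[C@]3(CCC[C@]2(C)C(=O)O3)CC(C2C(=O)C(C(C)C)=C2O[Si](C(C)C)(C(C)C)C(C)C)=C1 | intermediate
25 | ring C phenol: 14-hydroxy, 13-isopropyl, 12-triisopropylsiloxy, 7α-acetoxy | CC(=O)O[C@@H]1C[C@@H]2[C@]3(CCC[C@]2(C)C(=O)O3)Cc2cc(O[Si](C(C)C)(C(C)C)C(C)C)c(C(C)C)c(O)c12 | intermediate
26 | 12-O-triisopropylsilyl-7α-acetoxy-6,7-dihydroicetexone | CC(=O)O[C@@H]1C[C@@H]2[C@]3(CCC[C@]2(C)C(=O)O3)CC2=C1C(=O)C(C(C)C)=C(O[Si](C(C)C)(C(C)C)C(C)C)C2=O | intermediate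
27 | 7α-acetoxy-6,7-dihydroicetexone | CC(=O)O[C@@H]1C[C@@H]2[C@]3(CCC[C@]2(C)C(=O)O3)CC2=C1C(=O)C(C(C)C)=C(O)C2=O | target

**Step count and risks**

Total steps: 16. Longest linear sequence: 14 steps (3 → 4 → 6 → 8 → 10 → 11 → 12 → 14 → 15 → 16 → 17 → 19 → 25 → 26 → 27).

Step 4. What may go wrong: the prolinate catalyst may discriminate poorly between the faces of a 4,4-disubstituted vinylcarbenoid, and the cyclopropane may epimerize while the Cope rearrangement is slowed by the inward chain, both of which erode enantiopurity. The fallback sets out from 3 and replaces catalyst control by a traceless chiral enol ester. Iodo-acyloxylation of 3 with (S)-2-methoxy-2-phenylacetic acid in place of acetic acid should give (E)-5-chloro-1-iodopent-1-en-2-yl (S)-2-methoxy-2-phenylacetate F1. Palladium coupling with 5 as in step 3 should give tert-butyl (E)-7-chloro-2-diazo-4-{[(S)-2-methoxy-2-phenylacetyl]oxy}hept-3-enoate F2. F2 is united with 2 under achiral Rh2(OAc)4 and then heated, and the two diastereomeric cycloheptadienes are separated by chromatography. The one with the ring configuration of 8, the cycloheptadiene (S)-2-methoxy-2-phenylacetate F3, is treated with NaOEt in EtOH, which expels the auxiliary as its ethyl ester, and the route is rejoined at 10.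

Step 8. What may go wrong: during conjugation the dienol may expel the C10 carboxylate (vinylogous β-elimination through C20), opening the lactone. The fallback sets out from 11 and avoids any C7 carbonyl. Conjugate reduction with [(Ph3P)CuH]6 and PhMe2SiH followed by PhSeCl should give the α-phenylseleno ester F4. Oxidation with H2O2 and selenoxide elimination towards the allylic C8 should give the C6,C8-dienoate F5. Mukaiyama hydration (Co(acac)2, PhSiH3, O2) should then deliver the γ-hydroxy enoate with oxygen on the less hindered α-face, the 7α-hydroxy enoate F6. Acetylation (Ac2O, DMAP, pyridine) rejoins the route at 16.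

Step 3. What may go wrong: the alkenylpalladium intermediate may lose acetate to return the alkyne, or the diazo ester may decompose on palladium. The fallback sets out from 4 and builds the diazo group afterwards. Pd(PPh3)4-catalysed coupling of 4 with the Reformatsky reagent BrZnCH2CO2tBu should give tert-butyl (E)-4-acetoxy-7-chlorohept-3-enoate F7. Diazo transfer to its activated methylene with p-acetamidobenzenesulfonyl azide and DBU rejoins the route at 6.

**Further compounds**
F1 | step 4 | (E)-5-chloro-1-iodopent-1-en-2-yl (S)-2-methoxy-2-phenylacetate | CO[C@H](C(=O)O/C(CCCCl)=C/I)c1ccccc1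
F2 | step 4 | tert-butyl (E)-7-chloro-2-diazo-4-{[(S)-2-methoxy-2-phenylacetyl]oxy}hept-3-enoate | CO[C@H](C(=O)O/C(CCCCl)=C/C(=[N+]=[N-])C(=O)OC(C)(C)C)c1ccccc1
F3 | step 4 | cycloheptadiene (S)-2-methoxy-2-phenylacetate (analogue of 8 with the chiral acyloxy group on C10) | CCOC(=O)C(C)[C@@H]1C=CCC(C(=O)OC(C)(C)C)=C[C@@]1(OC(=O)[C@@H](OC)c1ccccc1)CCCCl
F4 | step 8 | α-phenylseleno ester (C9–SePh, C20 CH2, C6=C7) | C1=C[C@@H]2[C@]3(CCC[C@]2(C)C(=O)O3)CC([Se]c2ccccc2)(C(=O)OC(C)(C)C)C1
F5 | step 8 | C6,C8-dienoate (C9=C8–C7=C6, tert-butyl ester) | C1=C[C@@H]2[C@]3(CCC[C@]2(C)C(=O)O3)CC(C(=O)OC(C)(C)C)=C1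
F6 | step 8 | 7α-hydroxy enoate (C7 epimer of 15) | O[C@@H]1C[C@@H]2[C@]3(CCC[C@]2(C)C(=O)O3)CC(C(=O)OC(C)(C)C)=C1
F7 | step 3 | tert-butyl (E)-4-acetoxy-7-chlorohept-3-enoate | CC(=O)O/C(CCCCl)=C/CC(=O)OC(C)(C)C
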